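**Retrosynthetic overview**

1. Numbering used throughout: C1 ketone, C2=C3(CH3), C4, C5, C6(CH3)2, C7 (O-senecioyl), C8, C9 (O-isovaleryl), C10(CH3), C11. The cyclobutane is C4-C5-C11-C10, the six-membered ring is C1-C2-C3-C4-C10-C11, and the seven-membered ring is C4-C5-C6-C7-C8-C9-C10.
2. Endgame: the enone comes from a C1 silyl ether by oxidation and alkene shift, and the C7 ester by acylation. The C9 isovalerate and the anti C7 carbinol are set together by an Evans–Tishchenko reduction of a 9-hydroxy-7-ketone. An auxiliary 5-OH is removed by radical deoxygenation.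
3. Key disconnection C5–C6: a C5 cyclobutanone and a C6 benzoyloxy ketone, both acceptor carbons, are joined by SmI2 polarity reversal, which closes the seven-membered ring last.
4. Enabling feature: C5 and C10 are the two one-carbon bridges of the bicyclo[3.1.1]heptane. The C9–C6 chain on the face of C10 remote from the C1–C3 bridge therefore lies 1,3-diaxial under C5. C6 is quaternary and alpha to oxygenated C7, so it can be delivered as a regiodefined enolate.
5. The cyclobutane and six-membered ring form together by a vinylketene–alkene (2+2) of an acyclic C15 acid, which is assembled from three C5 units by two asymmetric aldol additions. Ring order: four- and six-membered rings in step 8, seven-membered ring in step 9.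

Key step: step 9

Assumption: in steps 2 and 6 the named antipode of the chiral boron reagent or Lewis-base catalyst is taken to give the drawn configuration; both antipodes of each are available.

**Step 1**
Reactants: 1 3-hydroxy-3-methylbutan-2-one
Product: 2 2-methyl-3-oxobutan-2-yl benzoate
Conditions: BzCl, Et3N, DMAP (cat.), CH2Cl2, reflux
Reagents that add atoms: benzoyl chloride O=C(Cl)c1ccccc1
Why: DMAP-catalysed acylation of the tertiary alcohol installs the leaving group that step 9 expels and leaves the methyl group as the only enolisable position; no stereocentre is formed.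

**Step 2**
Reactants: 2 2-methyl-3-oxobutan-2-yl benzoate; 3 (2E)-4,4-dimethoxy-2-methylbut-2-enal
Product: 4 (5R,6E)-5-hydroxy-8,8-dimethoxy-2,6-dimethyl-3-oxooct-6-en-2-yl benzoate
Conditions: (−)-Ipc2BCl, Et3N, Et2O, 0 °C; 3, −78 to −20 °C; H2O2, MeOH, pH 7 buffer
Reagents that add atoms: none
Why: Diisopinocampheylboron enolate aldol addition of a methyl ketone, in which enolisation can occur only at the methyl group and the chiral ligands on boron select the aldehyde face, setting future C9 as R by reagent control.

**Step 3**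
Reactants: 4 (5R,6E)-5-hydroxy-8,8-dimethoxy-2,6-dimethyl-3-oxooct-6-en-2-yl benzoate
Product: 5 (5R,6E)-2,6-dimethyl-3,8-dioxo-5-(triethylsilyloxy)oct-6-en-2-yl benzoate
Conditions: Et3SiOTf, 2,6-lutidine, CH2Cl2, 0 °C; then H2O
Reagents that add atoms: triethylsilyl trifluoromethanesulfonate CC[Si](CC)(CC)OS(=O)(=O)C(F)(F)F; water O
Why: The silyl triflate/lutidine pair silylates the hydroxyl group and converts the aldehyde-derived dimethyl acetal through a lutidinium intermediate into the enal on addition of water, under non-acidic conditions that leave the silyl ether, the E alkene and the stereocentre untouched.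

**Step 4**
Reactants: 6 3-methylbut-2-enoic acid
Product: 7 tert-butyl 3-methylbut-2-enoate
Conditions: Boc2O, DMAP (cat.), t-BuOH, rt to 40 °C
Reagents that add atoms: di-tert-butyl dicarbonate CC(C)(C)OC(=O)OC(=O)OC(C)(C)C
Why: DMAP-catalysed esterification through the mixed carbonic anhydride gives the ester that step 7 can cleave without aqueous base; no stereocentre is formed.

**Step 5**
Reactants: 7 tert-butyl 3-methylbut-2-enoate
Product: 8 tert-butyl[(1-tert-butoxy-3-methylbuta-1,3-dien-1-yl)oxy]dimethylsilane
Conditions: LiN(iPr)2, THF, −78 °C; t-BuMe2SiCl, DMPU, −78 °C to rt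
Reagents that add atoms: tert-butyldimethylsilyl chloride CC(C)(C)[Si](C)(C)Cl
Why: Gamma-deprotonation and O-silylation of the extended enolate give the silyl dienol ether (silyl ketene acetal formation), whose ketene acetal geometry has no consequence.

**Step 6**
Reactants: 5 (5R,6E)-2,6-dimethyl-3,8-dioxo-5-(triethylsilyloxy)oct-6-en-2-yl benzoate; 8 tert-butyl[(1-tert-butoxy-3-methylbuta-1,3-dien-1-yl)oxy]dimethylsilane
Product: 9 tert-butyl (2E,5S,6E,8R)-11-(benzoyloxy)-5-hydroxy-3,7,11-trimethyl-10-oxo-8-(triethylsilyloxy)dodeca-2,6-dienoate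
Conditions: SiCl4, (S,S)-bisphosphoramide from N,N'-dimethyl-1,1'-binaphthyl-2,2'-diamine with a pentane-1,5-diyl link (5 mol %), iPr2NEt (cat.), CH2Cl2, −78 °C; sat. aq NaHCO3
Reagents that add atoms: none
Why: Catalytic enantioselective vinylogous Mukaiyama aldol addition, in which the dienol ether reacts at its gamma carbon with the aldehyde only and the chiral Lewis-base-activated silicon cation sets future C1 as S independently of the remote C9 centre, giving the E enoate.

**Step 7**
Reactants: 9 tert-butyl (2E,5S,6E,8R)-11-(benzoyloxy)-5-hydroxy-3,7,11-trimethyl-10-oxo-8-(triethylsilyloxy)dodeca-2,6-dienoate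
Product: 11 (2E,5S,6E,8R)-11-(benzoyloxy)-5-(tert-butyldimethylsilyloxy)-3,7,11-trimethyl-10-oxo-8-(triethylsilyloxy)dodeca-2,6-dienoic acid, via silyl ester 10 (not isolated)
Conditions: t-BuMe2SiOTf, 2,6-lutidine, CH2Cl2, 0 °C to rt; then MeOH, 0 °C
Reagents that add atoms: tert-butyldimethylsilyl trifluoromethanesulfonate CC(C)(C)[Si](C)(C)OS(=O)(=O)C(F)(F)F
Why: The silyl triflate silylates the hydroxyl group and cleaves the tert-butyl ester (loss of 2-methylpropene) to a silyl ester that methanol solvolyses selectively, so the acid is set free without base that would endanger the benzoate or the beta-silyloxy ketone.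

**Step 8**
Reactants: 11 (2E,5S,6E,8R)-11-(benzoyloxy)-5-(tert-butyldimethylsilyloxy)-3,7,11-trimethyl-10-oxo-8-(triethylsilyloxy)dodeca-2,6-dienoic acid
Product: 14 7-[(1R)-4-(benzoyloxy)-4-methyl-3-oxo-1-(triethylsilyloxy)pentyl]-4-(tert-butyldimethylsilyloxy)-7-methyl-2-methylidenebicyclo[3.1.1]heptan-6-one (chain on C7 anti to the C2-C4 bridge; silyloxy group on C4 trans to the C7 bridge), via acid chloride 12 (not isolated), via vinylketene 13 (not isolated)
Conditions: 1-chloro-N,N,2-trimethylprop-1-en-1-amine, CH2Cl2, 0 °C; then slow addition to Et3N, toluene, reflux, high dilution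
Reagents that add atoms: none
Why: Intramolecular vinylketene–alkene (2+2) cycloaddition, in which the ketene carbonyl carbon (C5) bonds to the less substituted alkene carbon C11 and the ketene alpha carbon C4 to C10 to give the bridged skeleton; suprafacial addition to the E alkene puts the C9 chain on the carbonyl-bridge side of C10, and allylic 1,3-strain between the C10 methyl group and the C1 substituents lets the ketene reach only the alkene face opposite the silyloxy group, so C1 sets C4, C10 and C11.

**Step 9**
Reactants: 14 7-[(1R)-4-(benzoyloxy)-4-methyl-3-oxo-1-(triethylsilyloxy)pentyl]-4-(tert-butyldimethylsilyloxy)-7-methyl-2-methylidenebicyclo[3.1.1]heptan-6-one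
Product: 17 tricyclic diol ketone (longipinane skeleton: 1-OTBS; 3-methylidene; 5-OH towards the C1-C3 bridge; 7-oxo; 9-OH), via samarium enolate 15 (not isolated), via triethylsilyl ether 16 (not isolated)
Conditions: SmI2 (2.5 equiv), THF, −78 to −20 °C, high dilution; then AcOH/THF/H2O, rt
Reagents that add atoms: none
Why: Two single-electron transfers from SmI2 to the C7 ketone expel benzoate from C6 and turn this formerly electrophilic, fully substituted carbon into the carbon terminus of the regiodefined trivalent samarium enolate 15, which adds to the strained C5 cyclobutanone carbonyl, so that two acceptor carbons are joined. The closest known reaction type is the SmI2-mediated intramolecular Reformatsky-type aldol cyclisation of alpha-halo or alpha-acyloxy carbonyl compounds onto ketones, which is established for medium rings. The only ring closed is the seven-membered ring C4-C5-C6-C7-C8-C9-C10, by a 7-(enolendo)-exo-trig attack. The one new stereocentre, C5, is fixed by the tether: the chain hangs from the face of C10 remote from the C1–C3 bridge and can reach the C5 carbonyl only from that face, so O5 is pushed towards the bridge and C6 takes its place as in 25, C6 itself not being stereogenic. The step needs reduction of the benzoyloxy ketone before the cyclobutanone and enolate formation at C6 rather than C8; the chelating acyloxy ketone is the better electron acceptor at −78 °C, C6 bears no hydrogen so its enolate arises only by loss of benzoate and does not equilibrate in the aprotic medium (no beta-elimination at C9), the cyclobutanone has only bridgehead alpha hydrogens, and release of carbonyl strain drives the congested C5–C6 bond formation. The mild acidic work-up removes only the triethylsilyl group and frees the C9 hydroxyl for step 10.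

**Step 10**
Reactants: 17 tricyclic diol ketone; 18 3-methylbutanal
Product: 19 tricyclic 5,7-diol 9-(3-methylbutanoate) (1-OTBS; 3-methylidene; 7-OH anti to the 9-acyloxy group)
Conditions: SmI2 (30 mol %), 18 (excess), THF, −10 °C
Reagents that add atoms: none
Why: Evans–Tishchenko reaction, in which the less hindered secondary C9 hydroxyl forms the hemiacetal with 18 and transfers its hydride within a samarium chelate to the face of the C7 ketone that is syn to O9, giving the 7,9-anti diol with the isovalerate on O9 and the C7 hydroxyl free.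

**Step 11**
Reactants: 19 tricyclic 5,7-diol 9-(3-methylbutanoate); 6 3-methylbut-2-enoic acid
Product: 20 tricyclic 5-ol 7-(3-methylbut-2-enoate) 9-(3-methylbutanoate) (1-OTBS; 3-methylidene)
Conditions: DCC, DMAP, CH2Cl2, rt to 40 °C
Reagents that add atoms: none
Why: Steglich esterification acylates the secondary C7 hydroxyl in preference to the tertiary C5 hydroxyl with retention at C7, and the absence of a strong amine base avoids deconjugation of the senecioyl group.

**Step 12**
Reactants: 20 tricyclic 5-ol 7-(3-methylbut-2-enoate) 9-(3-methylbutanoate)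
Product: 21 the 5-O-(methyl oxalyl) ester of 20
Conditions: ClC(O)CO2Me, Et3N, DMAP, CH2Cl2, 0 °C to rt
Reagents that add atoms: methyl chlorooxoacetate COC(=O)C(=O)Cl
Why: Acylation with the small and very reactive oxalyl half-ester chloride activates the hindered tertiary alcohol, which cannot eliminate because its neighbours are two bridgeheads and a quaternary carbon.

**Step 13**
Reactants: 21 the 5-O-(methyl oxalyl) ester of 20
Product: 22 1-(tert-butyldimethylsilyloxy)-3-methylidene diester (5-H; all other centres as in 25)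
Conditions: Bu3SnH, AIBN, toluene, 110 °C
Reagents that add atoms: none
Why: Barton–McCombie-type radical deoxygenation of a tertiary oxalate, in which the C5 cyclobutyl radical is held in the cage and can take hydrogen only from the face towards the C1–C3 bridge, giving the C5 configuration of 25.

**Step 14**
Reactants: 22 1-(tert-butyldimethylsilyloxy)-3-methylidene diester
Product: 23 1-hydroxy-3-methylidene diester
Conditions: Bu4NF, AcOH, THF, rt to 40 °C
Reagents that add atoms: none
Why: Buffered fluoride desilylation frees the C1 hydroxyl without acid that would ionise the strained methylidene system and without base strong enough to touch the two esters.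

**Step 15**
Reactants: 23 1-hydroxy-3-methylidene diester
Product: 25 target CNP0214473.1, via unconjugated enone 24 (not isolated)
Conditions: DMP [1,1,1-triacetoxy-1,1-dihydro-1,2-benziodoxol-3(1H)-one], NaHCO3, CH2Cl2, 0 °C to rt; filter; then DBU (cat.), CH2Cl2, rt
Reagents that add atoms: none
Why: Periodinane oxidation removes the now spent C1 stereocentre, and base-catalysed isomerisation moves the exocyclic alkene into conjugation (C2=C3), while the bridgehead C11–H cannot epimerise and no ester lies beta to the ketone.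

**Compound list**

1 | 3-hydroxy-3-methylbutan-2-one | CC(=O)C(C)(C)O | starting material
2 | 2-methyl-3-oxobutan-2-yl benzoate | CC(=O)C(C)(C)OC(=O)c1ccccc1 | intermediate
3 | (2E)-4,4-dimethoxy-2-methylbut-2-enal | O=C/C(C)=C/C(OC)OC | starting material
4 | (5R,6E)-5-hydroxy-8,8-dimethoxy-2,6-dimethyl-3-oxooct-6-en-2-yl benzoate | CC(C)(OC(=O)c1ccccc1)C(=O)C[C@@H](O)/C(C)=C/C(OC)OC | intermediate
5 | (5R,6E)-2,6-dimethyl-3,8-dioxo-5-(triethylsilyloxy)oct-6-en-2-yl benzoate | CC(C)(OC(=O)c1ccccc1)C(=O)C[C@@H](O[Si](CC)(CC)CC)/C(C)=C/C=O | intermediate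
6 | 3-methylbut-2-enoic acid | CC(C)=CC(=O)O | starting material
7 | tert-butyl 3-methylbut-2-enoate | CC(C)=CC(=O)OC(C)(C)C | intermediate
8 | tert-butyl[(1-tert-butoxy-3-methylbuta-1,3-dien-1-yl)oxy]dimethylsilane (ketene acetal geometry not defined, inconsequential) | C=C(C)C=C(OC(C)(C)C)O[Si](C)(C)C(C)(C)C | intermediate
9 | tert-butyl (2E,5S,6E,8R)-11-(benzoyloxy)-5-hydroxy-3,7,11-trimethyl-10-oxo-8-(triethylsilyloxy)dodeca-2,6-dienoate | CC(C)(OC(=O)c1ccccc1)C(=O)C[C@@H](O[Si](CC)(CC)CC)/C(C)=C/[C@@H](O)C/C(C)=C/C(=O)OC(C)(C)C | intermediate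
10 | tert-butyldimethylsilyl ester of 11 | CC(C)(OC(=O)c1ccccc1)C(=O)C[C@@H](O[Si](CC)(CC)CC)/C(C)=C/[C@@H](O[Si](C)(C)C(C)(C)C)C/C(C)=C/C(=O)O[Si](C)(C)C(C)(C)C | intermediate
11 | (2E,5S,6E,8R)-11-(benzoyloxy)-5-(tert-butyldimethylsilyloxy)-3,7,11-trimethyl-10-oxo-8-(triethylsilyloxy)dodeca-2,6-dienoic acid | CC(C)(OC(=O)c1ccccc1)C(=O)C[C@@H](O[Si](CC)(CC)CC)/C(C)=C/[C@@H](O[Si](C)(C)C(C)(C)C)C/C(C)=C/C(=O)O | intermediate
12 | acid chloride of 11 | CC(C)(OC(=O)c1ccccc1)C(=O)C[C@@H](O[Si](CC)(CC)CC)/C(C)=C/[C@@H](O[Si](C)(C)C(C)(C)C)C/C(C)=C/C(=O)Cl | intermediate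
13 | vinylketene, (5S,6E,8R)-11-(benzoyloxy)-5-(tert-butyldimethylsilyloxy)-7,11-dimethyl-3-methylidene-8-(triethylsilyloxy)dodeca-1,6-diene-1,10-dione | CC(C)(OC(=O)c1ccccc1)C(=O)C[C@@H](O[Si](CC)(CC)CC)/C(C)=C/[C@@H](O[Si](C)(C)C(C)(C)C)CC(=C)C=C=O | intermediate
14 | bicyclo[3.1.1]heptan-6-one with the C9–C6 chain (see step 8) | CC(C)(OC(=O)c1ccccc1)C(=O)C[C@@H](O[Si](CC)(CC)CC)[C@@]2(C)[C@@H]3[C@@H](O[Si](C)(C)C(C)(C)C)CC(=C)[C@H]2C3=O | intermediate
15 | diiodosamarium enolate (C6=C7) of debenzoyloxylated 14 | CC(C)=C(O[Sm](I)I)C[C@@H](O[Si](CC)(CC)CC)[C@@]1(C)[C@@H]2[C@@H](O[Si](C)(C)C(C)(C)C)CC(=C)[C@H]1C2=O | intermediate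
16 | 9-O-triethylsilyl ether of 17 | O=C1C[C@@H](O[Si](CC)(CC)CC)[C@@]2(C)[C@@H]3[C@@H](O[Si](C)(C)C(C)(C)C)CC(=C)[C@H]2[C@]3(O)C1(C)C | intermediate
17 | tricyclic diol ketone (1-OTBS, 3-methylidene, 5-OH, 7-oxo, 9-OH) | O=C1C[C@@H](O)[C@@]2(C)[C@@H]3[C@@H](O[Si](C)(C)C(C)(C)C)CC(=C)[C@H]2[C@]3(O)C1(C)C | intermediate
18 | 3-methylbutanal | CC(C)CC=O | starting material
19 | tricyclic 5,7-diol 9-(3-methylbutanoate) | O[C@@H]1C[C@@H](OC(=O)CC(C)C)[C@@]2(C)[C@@H]3[C@@H](O[Si](C)(C)C(C)(C)C)CC(=C)[C@H]2[C@]3(O)C1(C)C | intermediate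
20 | tricyclic 5-ol 7-(3-methylbut-2-enoate) 9-(3-methylbutanoate) | CC(C)=CC(=O)O[C@@H]1C[C@@H](OC(=O)CC(C)C)[C@@]2(C)[C@@H]3[C@@H](O[Si](C)(C)C(C)(C)C)CC(=C)[C@H]2[C@]3(O)C1(C)C | intermediate
21 | 5-O-(methyl oxalyl) ester of 20 | CC(C)=CC(=O)O[C@@H]1C[C@@H](OC(=O)CC(C)C)[C@@]2(C)[C@@H]3[C@@H](O[Si](C)(C)C(C)(C)C)CC(=C)[C@H]2[C@]3(OC(=O)C(=O)OC)C1(C)C | intermediate
22 | 1-(tert-butyldimethylsilyloxy)-3-methylidene diester | CC(C)=CC(=O)O[C@@H]1C[C@@H](OC(=O)CC(C)C)[C@@]2(C)[C@@H]3[C@@H](O[Si](C)(C)C(C)(C)C)CC(=C)[C@H]2[C@@H]3C1(C)C | intermediate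
23 | 1-hydroxy-3-methylidene diester | CC(C)=CC(=O)O[C@@H]1C[C@@H](OC(=O)CC(C)C)[C@@]2(C)[C@@H]3[C@@H](O)CC(=C)[C@H]2[C@@H]3C1(C)C | intermediate
24 | 1-oxo-3-methylidene diester (unconjugated enone) | CC(C)=CC(=O)O[C@@H]1C[C@@H](OC(=O)CC(C)C)[C@@]2(C)[C@@H]3C(=O)CC(=C)[C@H]2[C@@H]3C1(C)C | intermediate
25 | CNP0214473.1 | CC(C)=CC(=O)O[C@@H]1C[C@@H](OC(=O)CC(C)C)[C@@]2(C)[C@@H]3C(=O)C=C(C)[C@H]2[C@@H]3C1(C)C | target

**Total step count:** 15. **Longest linear sequence:** 13 steps (1–3, then 6–15).

**Steps most likely to fail**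

Step 9. The samarium enolate may be protonated, or the congested aldolate may revert, before the ring is secured. The fallback separates enolate generation from bond formation and makes the latter irreversible.
- It sets out from 14. SmI2 in THF at −78 °C in the presence of Me3SiCl traps the enolate as the tetrasubstituted trimethylsilyl enol ether F1, which is isolated.
- F1 is closed by an intramolecular Mukaiyama aldol addition (BF3·OEt2, CH2Cl2, −78 °C; aqueous work-up).
- This returns to the route at 16, which is desilylated at O9 as in step 9.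

Step 8. The alkene carries two allylic silyloxy groups and is a weak nucleophile, so dimerisation of the vinylketene or loss of facial selectivity at reflux may overtake the cycloaddition. The fallback replaces the ketene by the more electrophilic keteniminium ion.
- It sets out from 11. Coupling with pyrrolidine (EDC, CH2Cl2) gives the pyrrolidine amide F2.
- Tf2O and 2,4,6-collidine in 1,2-dichloroethane generate the vinylketeniminium salt, which undergoes the same intramolecular (2+2) at or below room temperature to the cyclobutaniminium triflate F3.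
- Hydrolysis with aq NaHCO3 returns to the route at 14.

Step 12. Acylation of the tertiary C5 hydroxyl, flanked by C6 and by the C1 silyl ether, may stall. The fallback avoids any derivative.
- It sets out from 20. Titanium-catalysed radical dehydroxylation (Cp*TiCl3 (cat.), Zn, Et3SiCl, PhSiH3, THF, 60 °C) lets trivalent titanium abstract the tertiary hydroxyl group directly.
- The cage-bound C5 radical is then reduced by the silane.
- This returns to the route at 22 and bypasses 21.

**Further compounds**

F1 | step 9 | trimethylsilyl enol ether (C6=C7) derived from 14 | CC(C)=C(O[Si](C)(C)C)C[C@@H](O[Si](CC)(CC)CC)[C@@]1(C)[C@@H]2[C@@H](O[Si](C)(C)C(C)(C)C)CC(=C)[C@H]1C2=O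
F2 | step 8 | pyrrolidine amide of 11 | CC(C)(OC(=O)c1ccccc1)C(=O)C[C@@H](O[Si](CC)(CC)CC)/C(C)=C/[C@@H](O[Si](C)(C)C(C)(C)C)C/C(C)=C/C(=O)N1CCCC1
F3 | step 8 | cyclobutaniminium triflate corresponding to 14 | CC(C)(OC(=O)c1ccccc1)C(=O)C[C@@H](O[Si](CC)(CC)CC)[C@@]2(C)[C@@H]3[C@@H](O[Si](C)(C)C(C)(C)C)CC(=C)[C@H]2C3=[N+]4CCCC4.[O-]S(=O)(=O)C(F)(F)F
F0 | step 12 | none | none
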